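The labdane core is cut at C4–C5 and C1–C10 (labdane numbering), leaving ring B as 2-methylcyclohex-2-en-1-one. The key step exploits the fact that C5 and the quaternary C10 are neighbours in ring B, hold the two termini of ring A (C4, C1) in a trans relationship, and adjoin C9, which is carried as a ketone. In one operation an enantioselective Mukaiyama–Michael addition of a ketene silyl acetal forges C4–C5 and the resulting C9=C10 enol silane is allylated at C10, setting both stereocentres. The precursor set is simply the enone, the silyl ketene acetal and allyl bromide. Ring A is then closed at C3–C4 and the side chain attached at C9.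

Key step: step 1

Numbering: ring atoms carry labdane numbers (C1–C10); 4α-CH3 = C18, 4β-carbon = C19, 10β-CH3 = C20. The target is methyl (13E)-19-acetoxylabda-8,13-dien-15-oate, (4S,5R,10S).

Assumption: the oxazaborolidinium ion derived from (S)-α,α-diphenylprolinol is taken to expose the enone face that leads to (S)-C5; should the sense prove opposite, the (R)-derived catalyst is used and nothing else changes.

Step 1
Reactants: 1 2-methylcyclohex-2-en-1-one; 2 1-(tert-butyldimethylsilyloxy)-1-methoxyethene; 3 allyl bromide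
Product: 6 methyl 2-[(1S,2S)-2-methyl-3-oxo-2-(prop-2-en-1-yl)cyclohexyl]acetate, via TBS enol ether 4 (not isolated), via sulfonium enolate 5 (not isolated)
Conditions: C24H24BNO·HN(SO2CF3)2 [(S)-o-tolyl-oxazaborolidinium triflimide, 20 mol %], Ph3PO (25 mol %), toluene, −20 °C; evaporate volatiles; then 3 (excess), (Me2N)3S+ Me3SiF2− (TASF), THF, −78 → 0 °C
Reagents that add atoms: none
Why: The cationic boron Lewis acid binds the enone carbonyl, the ketene silyl acetal adds to C5 on the exposed enantioface (Mukaiyama–Michael addition), and silyl transfer to oxygen leaves the tetrasubstituted C9=C10 enol silane 4, which fixes where the second bond must form. Fluoride then cleaves the O–Si bond without touching the methyl ester (an alkyllithium would add to it), and the naked enolate 5 is C-allylated at C10 by SN2 displacement of bromide. The closest known reaction type is catalytic enantioselective Mukaiyama–Michael addition to cyclic enones followed by regiospecific fluoride-mediated alkylation of the enol silane (vicinal difunctionalisation of an enone); no ring is closed. C5 is set by the chiral oxazaborolidinium ion, and C10 by the C5 arm, which lies pseudoaxial to avoid allylic strain with the C10 methyl so that allyl bromide enters from the opposite face and the C1 and C4 arms end up trans. The step needs C- over O-allylation and no enolate migration to C8; a reactive allylic halide in excess, low temperature and the absence of a proton source should secure both.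

Step 2
Reactants: 6 methyl 2-[(1S,2S)-2-methyl-3-oxo-2-(prop-2-en-1-yl)cyclohexyl]acetate
Product: 7 methyl 2-[(6S,7S)-6-methyl-6-(prop-2-en-1-yl)-1,4-dioxaspiro[4.5]decan-7-yl]acetate
Conditions: HOCH2CH2OH, TsOH·H2O (cat.), benzene, reflux (Dean–Stark)
Reagents that add atoms: ethylene glycol, OCCO
Why: Acid-catalysed ketalisation with azeotropic water removal masks the only ketone (C9) before the strong-base and hydride steps; ketones flanked by a quaternary carbon ketalise normally, and the ester and alkene are inert.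

Step 3
Reactants: 7 methyl 2-[(6S,7S)-6-methyl-6-(prop-2-en-1-yl)-1,4-dioxaspiro[4.5]decan-7-yl]acetate
Product: 8 methyl 2-[(6S,7S)-6-(3-hydroxypropyl)-6-methyl-1,4-dioxaspiro[4.5]decan-7-yl]acetate
Conditions: 9-BBN, THF, 0 °C → rt; then 30% H2O2, aq. NaOAc, 0 °C → rt
Reagents that add atoms: hydrogen peroxide, OO
Why: Anti-Markovnikov hydroboration–oxidation of the monosubstituted alkene places oxygen on C3; 9-BBN does not reduce the ester and the buffered oxidation avoids saponification.

Step 4
Reactants: 8 methyl 2-[(6S,7S)-6-(3-hydroxypropyl)-6-methyl-1,4-dioxaspiro[4.5]decan-7-yl]acetate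
Product: 9 methyl 2-[(6S,7S)-6-(3-iodopropyl)-6-methyl-1,4-dioxaspiro[4.5]decan-7-yl]acetate
Conditions: I2, PPh3, imidazole, CH2Cl2, 0 °C → rt
Reagents that add atoms: iodine, II
Why: Appel-type iodination of the primary alcohol proceeds through the alkoxyphosphonium salt under imidazole buffering, which keeps the ketal intact.

Step 5
Reactants: 9 methyl 2-[(6S,7S)-6-(3-iodopropyl)-6-methyl-1,4-dioxaspiro[4.5]decan-7-yl]acetate
Product: 10 methyl (4'aS,8'aS)-8'a-methyloctahydro-2'H-spiro[1,3-dioxolane-2,1'-naphthalene]-5'-carboxylate (trans-fused ring A/B ester with C9 ketal; C4 epimers)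
Conditions: LiN(iPr)2, THF–DMPU, −78 → 0 °C (slow addition of 9)
Reagents that add atoms: none
Why: Kinetic deprotonation α to the ester and 6-exo-tet intramolecular enolate alkylation at the primary iodide close ring A at C3–C4; the trans-disposed arms on C5 and C10 can only give the trans-fused decalin, and the C4 configuration is erased in step 6.

Step 6
Reactants: 10 methyl (4'aS,8'aS)-8'a-methyloctahydro-2'H-spiro[1,3-dioxolane-2,1'-naphthalene]-5'-carboxylate
Product: 11 methyl (4'aR,5'S,8'aS)-5',8'a-dimethyloctahydro-2'H-spiro[1,3-dioxolane-2,1'-naphthalene]-5'-carboxylate (4α-CH3, 4β-CO2Me)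
Conditions: LiN(iPr)2, THF–DMPU, −78 → 0 °C; MeI, −78 °C → rt
Reagents that add atoms: iodomethane, CI
Why: Diastereoselective alkylation of the exocyclic ester enolate: the β face of C4 is blocked by the 1,3-diaxial C10 methyl group, so iodomethane enters from the α (equatorial) side and the ester is left axial (β), as C19 requires.

Step 7
Reactants: 11 methyl (4'aR,5'S,8'aS)-5',8'a-dimethyloctahydro-2'H-spiro[1,3-dioxolane-2,1'-naphthalene]-5'-carboxylate
Product: 12 methyl (1S,4aS,8aR)-1,4a-dimethyl-5-oxodecahydronaphthalene-1-carboxylate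
Conditions: 2 M HCl, THF, 50 °C
Reagents that add atoms: water, O
Why: Acid hydrolysis of the dioxolane frees the C9 ketone; the hindered quaternary ester survives and no stereocentre is epimerisable (C10 is quaternary, C5 is β to the carbonyl).

Step 8
Reactants: 12 methyl (1S,4aS,8aR)-1,4a-dimethyl-5-oxodecahydronaphthalene-1-carboxylate
Product: 13 methyl (1S,4aS,8aR)-1,4a,6-trimethyl-5-oxodecahydronaphthalene-1-carboxylate (C8 epimers)
Conditions: LiN(iPr)2, THF, −78 °C; MeI, −78 → 0 °C
Reagents that add atoms: iodomethane, CI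
Why: Ketone enolate methylation can occur only at C8 because C10 is quaternary and the C4 ester has no α-hydrogen; the C8 configuration is irrelevant as this carbon becomes sp2 in step 9.

Step 9
Reactants: 13 methyl (1S,4aS,8aR)-1,4a,6-trimethyl-5-oxodecahydronaphthalene-1-carboxylate
Product: 14 methyl (1S,4aS,8aR)-1,4a,6-trimethyl-5-{[(trifluoromethyl)sulfonyl]oxy}-1,2,3,4,4a,7,8,8a-octahydronaphthalene-1-carboxylate (C8=C9 enol triflate)
Conditions: LiN(iPr)2, THF, −78 → 0 °C; PhNTf2, −78 °C → rt
Reagents that add atoms: N-phenylbis(trifluoromethanesulfonimide), FC(F)(F)S(=O)(=O)N(c1ccccc1)S(=O)(=O)C(F)(F)F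
Why: Enolate O-triflation; the single remaining α-hydrogen (C8–H) forces the tetrasubstituted C8=C9 enolate, as in the standard preparation of enol triflates from 2,2,6-trisubstituted cyclohexanones.

Step 10
Reactants: 14 methyl (1S,4aS,8aR)-1,4a,6-trimethyl-5-{[(trifluoromethyl)sulfonyl]oxy}-1,2,3,4,4a,7,8,8a-octahydronaphthalene-1-carboxylate; 15 2-(2-bromoethyl)-2-methyl-1,3-dioxolane
Product: 17 methyl (1S,4aS,8aR)-1,4a,6-trimethyl-5-[2-(2-methyl-1,3-dioxolan-2-yl)ethyl]-1,2,3,4,4a,7,8,8a-octahydronaphthalene-1-carboxylate, via alkylzinc bromide 16 (not isolated)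
Conditions: 15, Zn dust, LiCl, THF, 40 °C; then 14, PdCl2(dppf) (5 mol %), THF–NMP, 60 °C
Reagents that add atoms: none
Why: Negishi coupling of a primary alkylzinc halide with an enol triflate forms C9–C11; the zinc reagent tolerates the ester and ketal, and cyclohexenyl triflates flanked by a quaternary carbon are established partners in palladium-catalysed cross-coupling.

Step 11
Reactants: 17 methyl (1S,4aS,8aR)-1,4a,6-trimethyl-5-[2-(2-methyl-1,3-dioxolan-2-yl)ethyl]-1,2,3,4,4a,7,8,8a-octahydronaphthalene-1-carboxylate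
Product: 19 4-[(4aR,5S,8aS)-5-(hydroxymethyl)-2,5,8a-trimethyl-3,4,4a,5,6,7,8,8a-octahydronaphthalen-1-yl]butan-2-one, via ketal alcohol 18 (not isolated)
Conditions: LiAlH4, THF, 0 °C → reflux; then 2 M HCl, THF, rt
Reagents that add atoms: water, O
Why: Hydride reduction of the hindered axial ester gives the C19 alcohol while the side-chain ketone is still masked, and the acidic work-up then hydrolyses the dioxolane; the tetrasubstituted alkene is inert to both.

Step 12
Reactants: 19 4-[(4aR,5S,8aS)-5-(hydroxymethyl)-2,5,8a-trimethyl-3,4,4a,5,6,7,8,8a-octahydronaphthalen-1-yl]butan-2-one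
Product: 20 methyl (2E)-5-[(4aR,5S,8aS)-5-(hydroxymethyl)-2,5,8a-trimethyl-3,4,4a,5,6,7,8,8a-octahydronaphthalen-1-yl]-3-methylpent-2-enoate
Conditions: (MeO)2P(O)CH2CO2Me (slight excess over base), NaH, THF, 0 °C → reflux
Reagents that add atoms: trimethyl phosphonoacetate, COC(=O)CP(=O)(OC)OC
Why: Horner–Wadsworth–Emmons olefination of the methyl ketone should favour the 13E enoate, with the ester anti to the larger CH2CH2R group; the minor Z isomer is removed by chromatography, and the stabilised phosphonate anion does not deprotonate the neopentyl alcohol.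

Step 13
Reactants: 20 methyl (2E)-5-[(4aR,5S,8aS)-5-(hydroxymethyl)-2,5,8a-trimethyl-3,4,4a,5,6,7,8,8a-octahydronaphthalen-1-yl]-3-methylpent-2-enoate
Product: 21 methyl (2E)-5-[(4aR,5S,8aS)-5-(acetoxymethyl)-2,5,8a-trimethyl-3,4,4a,5,6,7,8,8a-octahydronaphthalen-1-yl]-3-methylpent-2-enoate (target)
Conditions: Ac2O, pyridine, DMAP (cat.), CH2Cl2, rt
Reagents that add atoms: acetic anhydride, CC(=O)OC(C)=O
Why: DMAP-catalysed acylation of the primary alcohol installs the base-sensitive acetate last, under conditions that leave the enoate and the ring alkene untouched.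

Compound list
1 | 2-methylcyclohex-2-en-1-one | CC1=CCCCC1=O | starting material
2 | 1-(tert-butyldimethylsilyloxy)-1-methoxyethene | C=C(OC)O[Si](C)(C)C(C)(C)C | starting material
3 | allyl bromide (3-bromoprop-1-ene) | C=CCBr | starting material
4 | methyl 2-[(1S)-3-(tert-butyldimethylsilyloxy)-2-methylcyclohex-2-en-1-yl]acetate (C9=C10 enol silane; not isolated) | COC(=O)C[C@@H]1CCCC(O[Si](C)(C)C(C)(C)C)=C1C | intermediate
5 | tris(dimethylamino)sulfonium (6S)-6-(2-methoxy-2-oxoethyl)-2-methylcyclohex-1-en-1-olate (C9=C10 enolate; not isolated) | COC(=O)C[C@@H]1CCCC([O-])=C1C.CN(C)[S+](N(C)C)N(C)C | intermediate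
6 | methyl 2-[(1S,2S)-2-methyl-3-oxo-2-(prop-2-en-1-yl)cyclohexyl]acetate (allyl trans to the acetate arm) | O=C1CCC[C@@H](CC(=O)OC)[C@]1(C)CC=C | intermediate
7 | methyl 2-[(6S,7S)-6-methyl-6-(prop-2-en-1-yl)-1,4-dioxaspiro[4.5]decan-7-yl]acetate | C12(OCCO1)CCC[C@@H](CC(=O)OC)[C@]2(C)CC=C | intermediate
8 | methyl 2-[(6S,7S)-6-(3-hydroxypropyl)-6-methyl-1,4-dioxaspiro[4.5]decan-7-yl]acetate | C12(OCCO1)CCC[C@@H](CC(=O)OC)[C@]2(C)CCCO | intermediate
9 | methyl 2-[(6S,7S)-6-(3-iodopropyl)-6-methyl-1,4-dioxaspiro[4.5]decan-7-yl]acetate | C12(OCCO1)CCC[C@@H](CC(=O)OC)[C@]2(C)CCCI | intermediate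
10 | methyl (4'aS,8'aS)-8'a-methyloctahydro-2'H-spiro[1,3-dioxolane-2,1'-naphthalene]-5'-carboxylate (5α-H, 10β-CH3, C4 epimers) | C12(OCCO1)CCC[C@H]3C(C(=O)OC)CCC[C@]23C | intermediate
11 | methyl (4'aR,5'S,8'aS)-5',8'a-dimethyloctahydro-2'H-spiro[1,3-dioxolane-2,1'-naphthalene]-5'-carboxylate | C12(OCCO1)CCC[C@H]3[C@@](C)(C(=O)OC)CCC[C@]23C | intermediate
12 | methyl (1S,4aS,8aR)-1,4a-dimethyl-5-oxodecahydronaphthalene-1-carboxylate | O=C1CCC[C@H]2[C@@](C)(C(=O)OC)CCC[C@]12C | intermediate
13 | methyl (1S,4aS,8aR)-1,4a,6-trimethyl-5-oxodecahydronaphthalene-1-carboxylate (C8 epimers) | O=C1C(C)CC[C@H]2[C@@](C)(C(=O)OC)CCC[C@]12C | intermediate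
14 | methyl (1S,4aS,8aR)-1,4a,6-trimethyl-5-{[(trifluoromethyl)sulfonyl]oxy}-1,2,3,4,4a,7,8,8a-octahydronaphthalene-1-carboxylate | FC(F)(F)S(=O)(=O)OC1=C(C)CC[C@H]2[C@@](C)(C(=O)OC)CCC[C@]12C | intermediate
15 | 2-(2-bromoethyl)-2-methyl-1,3-dioxolane | CC1(CCBr)OCCO1 | starting material
16 | [2-(2-methyl-1,3-dioxolan-2-yl)ethyl]zinc bromide (not isolated) | CC1(CC[Zn]Br)OCCO1 | intermediate
17 | methyl (1S,4aS,8aR)-1,4a,6-trimethyl-5-[2-(2-methyl-1,3-dioxolan-2-yl)ethyl]-1,2,3,4,4a,7,8,8a-octahydronaphthalene-1-carboxylate | CC1(CCC2=C(C)CC[C@H]3[C@@](C)(C(=O)OC)CCC[C@]23C)OCCO1 | intermediate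
18 | [(1S,4aS,8aR)-1,4a,6-trimethyl-5-[2-(2-methyl-1,3-dioxolan-2-yl)ethyl]-1,2,3,4,4a,7,8,8a-octahydronaphthalen-1-yl]methanol (not isolated) | CC1(CCC2=C(C)CC[C@H]3[C@@](C)(CO)CCC[C@]23C)OCCO1 | intermediate
19 | 4-[(4aR,5S,8aS)-5-(hydroxymethyl)-2,5,8a-trimethyl-3,4,4a,5,6,7,8,8a-octahydronaphthalen-1-yl]butan-2-one | CC(=O)CCC1=C(C)CC[C@H]2[C@@](C)(CO)CCC[C@]12C | intermediate
20 | methyl (2E)-5-[(4aR,5S,8aS)-5-(hydroxymethyl)-2,5,8a-trimethyl-3,4,4a,5,6,7,8,8a-octahydronaphthalen-1-yl]-3-methylpent-2-enoate | COC(=O)/C=C(\C)CCC1=C(C)CC[C@H]2[C@@](C)(CO)CCC[C@]12C | intermediate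
21 | methyl (2E)-5-[(4aR,5S,8aS)-5-(acetoxymethyl)-2,5,8a-trimethyl-3,4,4a,5,6,7,8,8a-octahydronaphthalen-1-yl]-3-methylpent-2-enoate | COC(=O)/C=C(\C)CCC1=C(C)CC[C@H]2[C@@](C)(COC(C)=O)CCC[C@]12C | target

Total step count: 13. Longest linear sequence: 13 steps (1 → 21); the zinc reagent 16 is made in the flask in step 10.

Steps most likely to fail

Step 1. The α-methyl group slows conjugate addition and removes the α-C–H contact that usually helps to organise an enone on the boron catalyst, so enantioface discrimination may be weak; a second failure mode is proton transfer or O-allylation during the fluoride-triggered alkylation. The fallback sets out from 1 and comes back at 6, fixing C5 by reagent-controlled reduction and sigmatropic chirality transfer. Reduction of 1 with catecholborane and the (R)-methyl-oxazaborolidine C18H20BNO should give (S)-2-methylcyclohex-2-en-1-ol F1. Johnson–Claisen rearrangement with trimethyl orthoacetate (cat. propionic acid, 140 °C) moves the carbinol configuration suprafacially to C5 and should give methyl 2-[(1S)-2-methylcyclohex-2-en-1-yl]acetate F2. Hydroboration–oxidation (BH3·SMe2, 0 °C; buffered H2O2) should give methyl 2-[(1S)-3-hydroxy-2-methylcyclohexyl]acetate F3, and Dess–Martin oxidation methyl 2-[(1S)-2-methyl-3-oxocyclohexyl]acetate F4. Thermodynamic silylation (TMSCl, NaI, Et3N, MeCN) should give the more substituted enol silane methyl 2-[(1S)-2-methyl-3-(trimethylsilyloxy)cyclohex-2-en-1-yl]acetate F5, which with TASF and 3, as in the second stage of step 1, should give 6.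

Step 10. Oxidative addition and transmetalation at a tetrasubstituted triflate beside the quaternary C10 may be slow, so that triflate cleavage or protodemetalation of the zinc reagent competes with coupling. The fallback sets out from 14 and comes back at 17, replacing the sp2–sp3 coupling by an insertion that needs no bulky organometallic partner. Heck reaction of 14 with but-3-en-2-one (Pd(OAc)2, PPh3, Et3N, DMF, 70 °C) should give the dienone methyl 13-oxo-14,15-dinorlabda-8,11E-dien-19-oate F6. Conjugate reduction of the disubstituted enone double bond with [(Ph3P)CuH]6 in wet benzene should give methyl 13-oxo-14,15-dinorlabd-8-en-19-oate F7. Ketalisation (ethylene glycol, TsOH, benzene, reflux) then returns 17.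

Step 12. The two groups on the ketone carbon (CH3 and CH2CH2R) differ little in size, so the olefination may show incomplete E/Z control and the isomers may be hard to separate. The fallback sets out from 14 and comes back at 21, with the alkene geometry brought in by a reagent of fixed configuration.
- Stille coupling of 14 with tributyl(vinyl)stannane (Pd(PPh3)4, LiCl, THF, reflux) should give methyl (1S,4aS,8aR)-5-ethenyl-1,4a,6-trimethyl-1,2,3,4,4a,7,8,8a-octahydronaphthalene-1-carboxylate F8.
- LiAlH4 reduction should give the C19 alcohol [(1S,4aS,8aR)-5-ethenyl-1,4a,6-trimethyl-1,2,3,4,4a,7,8,8a-octahydronaphthalen-1-yl]methanol F9.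
- Ac2O/pyridine should give its acetate [(1S,4aS,8aR)-5-ethenyl-1,4a,6-trimethyl-1,2,3,4,4a,7,8,8a-octahydronaphthalen-1-yl]methyl acetate F10.
- 9-BBN should add to the vinyl terminus to give the B-alkyl borane 9-{2-[(4aR,5S,8aS)-5-(acetoxymethyl)-2,5,8a-trimethyl-3,4,4a,5,6,7,8,8a-octahydronaphthalen-1-yl]ethyl}-9-borabicyclo[3.3.1]nonane F11.
- F11 is coupled in the same flask (Suzuki–Miyaura; PdCl2(dppf), K3PO4, DMF–THF, 50 °C) with methyl (E)-3-{[(trifluoromethyl)sulfonyl]oxy}but-2-enoate F12, made from methyl acetoacetate with Tf2O and aqueous Me4NOH. Coupling with retention of geometry should give 21.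

Further compounds
F1 | step 1 | (S)-2-methylcyclohex-2-en-1-ol | O[C@H]1CCCC=C1C
F2 | step 1 | methyl 2-[(1S)-2-methylcyclohex-2-en-1-yl]acetate | COC(=O)C[C@@H]1CCCC=C1C
F3 | step 1 | methyl 2-[(1S)-3-hydroxy-2-methylcyclohexyl]acetate (mixture at C9 and C10) | COC(=O)C[C@@H]1CCCC(O)C1C
F4 | step 1 | methyl 2-[(1S)-2-methyl-3-oxocyclohexyl]acetate (C10 epimers) | COC(=O)C[C@@H]1CCCC(=O)C1C
F5 | step 1 | methyl 2-[(1S)-2-methyl-3-(trimethylsilyloxy)cyclohex-2-en-1-yl]acetate | COC(=O)C[C@@H]1CCCC(O[Si](C)(C)C)=C1C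
F6 | step 10 | methyl 13-oxo-14,15-dinorlabda-8,11E-dien-19-oate | CC(=O)/C=C/C1=C(C)CC[C@H]2[C@@](C)(C(=O)OC)CCC[C@]12C
F7 | step 10 | methyl 13-oxo-14,15-dinorlabd-8-en-19-oate | CC(=O)CCC1=C(C)CC[C@H]2[C@@](C)(C(=O)OC)CCC[C@]12C
F8 | step 12 | methyl (1S,4aS,8aR)-5-ethenyl-1,4a,6-trimethyl-1,2,3,4,4a,7,8,8a-octahydronaphthalene-1-carboxylate | C=CC1=C(C)CC[C@H]2[C@@](C)(C(=O)OC)CCC[C@]12C
F9 | step 12 | [(1S,4aS,8aR)-5-ethenyl-1,4a,6-trimethyl-1,2,3,4,4a,7,8,8a-octahydronaphthalen-1-yl]methanol | C=CC1=C(C)CC[C@H]2[C@@](C)(CO)CCC[C@]12C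
F10 | step 12 | [(1S,4aS,8aR)-5-ethenyl-1,4a,6-trimethyl-1,2,3,4,4a,7,8,8a-octahydronaphthalen-1-yl]methyl acetate | C=CC1=C(C)CC[C@H]2[C@@](C)(COC(C)=O)CCC[C@]12C
F11 | step 12 | 9-{2-[(4aR,5S,8aS)-5-(acetoxymethyl)-2,5,8a-trimethyl-3,4,4a,5,6,7,8,8a-octahydronaphthalen-1-yl]ethyl}-9-borabicyclo[3.3.1]nonane | B1(C2CCCC1CCC2)CCC1=C(C)CC[C@H]2[C@@](C)(COC(C)=O)CCC[C@]12C
F12 | step 12 | methyl (E)-3-{[(trifluoromethyl)sulfonyl]oxy}but-2-enoate | COC(=O)/C=C(\C)OS(=O)(=O)C(F)(F)F
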